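The route rests on cutting the side chain between its methyl-bearing alkene carbon C4′ and the oxygenated methylene C5′ of the allylic p-coumarate. The feature exploited is that C5′ is an O-acylated CH2 on an sp2 carbon: it is the decarboxylation residue of an O-coumaroyl glycolic acid, while C4′ can be carried as a geometrically defined (E)-vinyl iodide on the finished 2,3,4,7-tetrahydrooxepine core. A nickel-electrocatalytic decarboxylative alkenylation joins the N-acyloxyphthalimide of that glycolate to the vinyl iodide, forming the C4′–C5′ bond and the complete allylic ester in one operation with retention of alkene geometry. The core comes from an enantioselective aldol, etherification and ring-closing metathesis.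

Key step: step 14

Assumption: the Cu(OTf)2/bis(oxazoline) aldol is taken to follow its usual square-planar chelate model with keto ester 8, so that the (R,R)-ligand gives the (R)-carbinol.

Step 1
Reactants: 1 2′,5′-dihydroxyacetophenone
Product: 2 1-[2,5-bis(tert-butyldimethylsilyloxy)phenyl]ethanone
Conditions: TBSCl (2.5 equiv), imidazole, DMF, rt
Reagents that add atoms: tert-butyldimethylsilyl chloride, CC(C)(C)[Si](C)(C)Cl
Why: Silyl ether formation on both phenols, the hydrogen-bonded ortho phenol reacting more slowly but completely with excess reagent, gives fluoride-labile protection that should survive all later steps.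

Step 2
Reactants: 2 1-[2,5-bis(tert-butyldimethylsilyloxy)phenyl]ethanone
Product: 3 {1-[2,5-bis(tert-butyldimethylsilyloxy)phenyl]ethenyloxy}trimethylsilane
Conditions: TMSOTf, Et3N, CH2Cl2, 0 °C
Reagents that add atoms: trimethylsilyl triflate, C[Si](C)(C)OS(=O)(=O)C(F)(F)F
Why: Soft enolisation of the methyl ketone gives the terminal enolsilane without a free enolate, so the ortho silyloxy group cannot migrate.

Step 3
Reactants: 4 2-(trimethylsilyl)ethanol; 5 oxalyl chloride; 6 but-3-en-1-ylmagnesium bromide
Product: 8 2-(trimethylsilyl)ethyl 2-oxohex-5-enoate, via 2-(trimethylsilyl)ethyl chlorooxoacetate 7 (not isolated)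
Conditions: 5 (excess), Et2O, 0 °C → rt, evaporate; then 6 (1.0 equiv, slow addition), CuBr·SMe2 (cat.), LiBr, THF, −78 °C
Reagents that add atoms: none
Why: Alcoholysis of one acyl chloride of oxalyl chloride gives half-ester chloride 7, and acylation of the Grignard reagent under catalysis by monovalent copper at −78 °C stops at the α-keto ester because the acyl chloride is far more reactive than the ketone formed.

Step 4
Reactants: 3 {1-[2,5-bis(tert-butyldimethylsilyloxy)phenyl]ethenyloxy}trimethylsilane; 8 2-(trimethylsilyl)ethyl 2-oxohex-5-enoate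
Product: 10 2-(trimethylsilyl)ethyl (2R)-2-{2-[2,5-bis(tert-butyldimethylsilyloxy)phenyl]-2-oxoethyl}-2-hydroxyhex-5-enoate, via tertiary trimethylsilyl ether 9 (not isolated)
Conditions: Cu(OTf)2 (10 mol%), 2,2′-(propane-2,2-diyl)bis[(4R)-4-tert-butyl-4,5-dihydrooxazole] (11 mol%), THF, −78 °C; then 1 M HCl, THF, 0 °C
Reagents that add atoms: none
Why: In this chiral Lewis acid-catalysed Mukaiyama aldol addition, keto ester 8 chelates divalent copper through both carbonyl oxygens in a square-planar complex, the tert-butyl group of the (R,R)-ligand shields the si face of the ketone, and enolsilane 3 adds to the re face to set the (R)-configured quaternary carbinol, which the acidic work-up frees from silyl ether 9.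

Step 5
Reactants: 11 but-2-yn-1-ol
Product: 14 (2E)-3-iodobut-2-en-1-ol, via diisobutylaluminium but-2-yn-1-olate 12 (not isolated), via alkenylzirconocene chloride 13 (not isolated)
Conditions: i-Bu2AlH (1.0 equiv), THF, 0 °C; then Cp2ZrCl2 (1.3 equiv), i-Bu2AlH (1.3 equiv), THF, 0 °C → rt; then I2, −78 → 0 °C; 1 M HCl work-up
Reagents that add atoms: iodine, II
Why: In this hydrozirconation–iodination of an internal alkyne, Cp2Zr(H)Cl made in the flask adds syn to the aluminium alkoxide with zirconium on the less hindered, methyl-bearing carbon, and iodinolysis with retention gives the (E)-iodoalkene in which methyl and CH2OH are cis.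

Step 6
Reactants: 14 (2E)-3-iodobut-2-en-1-ol
Product: 15 (2E)-1-bromo-3-iodobut-2-ene
Conditions: CBr4, PPh3, CH2Cl2, 0 °C
Reagents that add atoms: carbon tetrabromide, BrC(Br)(Br)Br
Why: The Appel reaction converts the primary allylic alcohol into the bromide by SN2 displacement of the oxyphosphonium group under neutral conditions, leaving the vinyl iodide and its geometry untouched.

Step 7
Reactants: 16 2-methylprop-2-en-1-ol; 15 (2E)-1-bromo-3-iodobut-2-ene
Product: 18 (5E)-6-iodo-2-methylidenehept-5-en-1-ol, via dilithiated 2-methylprop-2-en-1-ol 17 (not isolated)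
Conditions: 16 (2.4 equiv), n-BuLi (4.6 equiv), TMEDA, Et2O/hexane, 0 °C → rt; then 15 (1 equiv), THF, −78 → −20 °C
Reagents that add atoms: none
Why: Double deprotonation of methallyl alcohol gives an allyllithium with two equivalent CH2 termini, which should alkylate the primary allylic bromide by SN2 at −78 °C faster than iodine–lithium exchange, an exchange that is uphill for a stabilised allyl anion.

Step 8
Reactants: 18 (5E)-6-iodo-2-methylidenehept-5-en-1-ol
Product: 19 (5E)-6-iodo-2-methylidenehept-5-en-1-yl 2,2,2-trichloroacetimidate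
Conditions: Cl3CCN, DBU (cat.), CH2Cl2, 0 °C
Reagents that add atoms: trichloroacetonitrile, N#CC(Cl)(Cl)Cl
Why: Base-catalysed addition of the alcohol to trichloroacetonitrile gives an allylic trichloroacetimidate, an electrophile that acid alone can activate.

Step 9
Reactants: 10 2-(trimethylsilyl)ethyl (2R)-2-{2-[2,5-bis(tert-butyldimethylsilyloxy)phenyl]-2-oxoethyl}-2-hydroxyhex-5-enoate; 19 (5E)-6-iodo-2-methylidenehept-5-en-1-yl 2,2,2-trichloroacetimidate
Product: 20 2-(trimethylsilyl)ethyl (2R)-2-{2-[2,5-bis(tert-butyldimethylsilyloxy)phenyl]-2-oxoethyl}-2-{[(5E)-6-iodo-2-methylidenehept-5-en-1-yl]oxy}hex-5-enoate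
Conditions: 19 (2 equiv), TfOH (10 mol%), cyclohexane/CH2Cl2, 0 °C → rt
Reagents that add atoms: none
Why: In this acid-catalysed O-alkylation by a trichloroacetimidate, protonated 19 releases trichloroacetamide and a 2-alkylallyl cation with identical termini that the tertiary hydroxyl traps without base, so retro-aldol cleavage and β-elimination are avoided and the stereocenter, whose C–O bond is not broken, is untouched.

Step 10
Reactants: 20 2-(trimethylsilyl)ethyl (2R)-2-{2-[2,5-bis(tert-butyldimethylsilyloxy)phenyl]-2-oxoethyl}-2-{[(5E)-6-iodo-2-methylidenehept-5-en-1-yl]oxy}hex-5-enoate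
Product: 21 2-(trimethylsilyl)ethyl (2R)-2-{2-[2,5-bis(tert-butyldimethylsilyloxy)phenyl]-2-oxoethyl}-6-[(3E)-4-iodopent-3-en-1-yl]-2,3,4,7-tetrahydrooxepine-2-carboxylate
Conditions: second-generation Grubbs catalyst (5 mol%), CH2Cl2 (0.005 M), 40 °C
Reagents that add atoms: none
Why: In this ring-closing metathesis the ruthenium carbene loads on the monosubstituted butenyl alkene and closes onto the 1,1-disubstituted allyl ether alkene to form the trisubstituted C5=C6 alkene of the seven-membered ring with loss of ethylene, while the trisubstituted vinyl iodide is too hindered and electron-poor to engage.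

Step 11
Reactants: 22 (2E)-3-(4-hydroxyphenyl)prop-2-enoic acid (p-coumaric acid)
Product: 24 (2E)-3-[4-(tert-butyldimethylsilyloxy)phenyl]prop-2-enoic acid, via tert-butyldimethylsilyl ester 23 (not isolated)
Conditions: TBSCl (2.4 equiv), imidazole, DMF, rt; then AcOH/THF/H2O, rt
Reagents that add atoms: tert-butyldimethylsilyl chloride, CC(C)(C)[Si](C)(C)Cl
Why: Silylation of phenol and acid followed by selective hydrolysis of the much more labile silyl ester leaves only the phenol protected.

Step 12
Reactants: 24 (2E)-3-[4-(tert-butyldimethylsilyloxy)phenyl]prop-2-enoic acid; 25 glycolic acid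
Product: 27 {[(2E)-3-[4-(tert-butyldimethylsilyloxy)phenyl]prop-2-enoyl]oxy}acetic acid, via acid chloride 26 (not isolated)
Conditions: (COCl)2 (5), DMF (cat.), CH2Cl2, 0 °C → rt, evaporate; then 25 (3 equiv), pyridine, THF, 0 °C → rt
Reagents that add atoms: none
Why: Acyl chloride formation and nucleophilic acyl substitution by the hydroxyl of excess glycolic acid give the O-acyl glycolic acid, any mixed anhydride at the carboxyl group passing its acyl group on to hydroxyl.

Step 13
Reactants: 27 {[(2E)-3-[4-(tert-butyldimethylsilyloxy)phenyl]prop-2-enoyl]oxy}acetic acid; 28 N-hydroxyphthalimide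
Product: 29 1,3-dioxoisoindolin-2-yl {[(2E)-3-[4-(tert-butyldimethylsilyloxy)phenyl]prop-2-enoyl]oxy}acetate
Conditions: N,N′-diisopropylcarbodiimide, DMAP (cat.), CH2Cl2, rt
Reagents that add atoms: none
Why: Carbodiimide coupling of the Steglich type converts the acid into its N-hydroxyphthalimide ester, the redox-active ester needed for reductive decarboxylation.

Step 14
Reactants: 21 2-(trimethylsilyl)ethyl (2R)-2-{2-[2,5-bis(tert-butyldimethylsilyloxy)phenyl]-2-oxoethyl}-6-[(3E)-4-iodopent-3-en-1-yl]-2,3,4,7-tetrahydrooxepine-2-carboxylate; 29 1,3-dioxoisoindolin-2-yl {[(2E)-3-[4-(tert-butyldimethylsilyloxy)phenyl]prop-2-enoyl]oxy}acetate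
Product: 30 2-(trimethylsilyl)ethyl (2R)-2-{2-[2,5-bis(tert-butyldimethylsilyloxy)phenyl]-2-oxoethyl}-6-[(3E)-5-{[(2E)-3-[4-(tert-butyldimethylsilyloxy)phenyl]prop-2-enoyl]oxy}-4-methylpent-3-en-1-yl]-2,3,4,7-tetrahydrooxepine-2-carboxylate
Conditions: 29 (2 equiv), NiCl2·6H2O (20 mol%), 2,2′-bipyridine (20 mol%), AgNO3 (0.3 equiv), LiCl, DMF, Mg anode, reticulated vitreous carbon cathode, undivided cell, constant current, rt
Reagents that add atoms: none
Why: This is a nickel-electrocatalytic decarboxylative alkenylation, a reductive cross-electrophile coupling of a redox-active ester with an alkenyl iodide: cathodic reduction at the silver-coated cathode gives low-valent nickel–bipyridine, zerovalent nickel inserts into the C–I bond of 21 with retention of geometry, single-electron reduction of 29 releases phthalimide anion and CO2 to give the (acyloxy)methyl radical, the alkenylnickel species captures it, and reductive elimination from trivalent nickel forms the C4′–C5′ bond while the magnesium anode supplies the electrons. The closest known reactions are nickel-catalysed decarboxylative alkenylations of N-acyloxyphthalimides with alkenyl halides or alkenylzinc reagents, including electrochemical variants used to assemble trisubstituted alkenes, and nickel-catalysed decarboxylative couplings of α-oxygenated acids. No ring is closed and no stereocenter is formed; the quaternary center C2 is remote and untouched. The step needs retention of the (E)-alkene geometry, which is secured because oxidative addition and reductive elimination at nickel are stereoretentive and the radical is generated on the other partner. It also needs chemoselectivity over the aryl ketone, the cinnamate and the product allylic ester, which should follow from the mild potential of the nickel/silver system and the much faster reaction of low-valent nickel with the vinyl iodide, with excess 29 compensating for radical lost to reduction or dimerisation.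

Step 15
Reactants: 30 2-(trimethylsilyl)ethyl (2R)-2-{2-[2,5-bis(tert-butyldimethylsilyloxy)phenyl]-2-oxoethyl}-6-[(3E)-5-{[(2E)-3-[4-(tert-butyldimethylsilyloxy)phenyl]prop-2-enoyl]oxy}-4-methylpent-3-en-1-yl]-2,3,4,7-tetrahydrooxepine-2-carboxylate
Product: 31 (2R)-2-[2-(2,5-dihydroxyphenyl)-2-oxoethyl]-6-[(3E)-5-{[(2E)-3-(4-hydroxyphenyl)prop-2-enoyl]oxy}-4-methylpent-3-en-1-yl]-2,3,4,7-tetrahydrooxepine-2-carboxylic acid (CNP0602535.1)
Conditions: TASF, (Me2N)3S+ Me3SiF2− (6 equiv), DMF, 0 °C → rt; then 0.1 M HCl to pH 3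
Reagents that add atoms: none
Why: Fluoride-induced global desilylation should cleave the three aryl silyl ethers and fragment the 2-(trimethylsilyl)ethyl ester to ethylene and carboxylate under nearly neutral anhydrous conditions that leave the allylic p-coumarate, the β-alkoxy ketone and the C2 stereocenter intact.

Compound list
1 | 2′,5′-dihydroxyacetophenone | CC(=O)c1cc(O)ccc1O | starting material
2 | 1-[2,5-bis(tert-butyldimethylsilyloxy)phenyl]ethanone | CC(=O)c1cc(O[Si](C)(C)C(C)(C)C)ccc1O[Si](C)(C)C(C)(C)C | intermediate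
3 | {1-[2,5-bis(tert-butyldimethylsilyloxy)phenyl]ethenyloxy}trimethylsilane | C=C(O[Si](C)(C)C)c1cc(O[Si](C)(C)C(C)(C)C)ccc1O[Si](C)(C)C(C)(C)C | intermediate
4 | 2-(trimethylsilyl)ethanol | C[Si](C)(C)CCO | starting material
5 | oxalyl chloride | O=C(Cl)C(=O)Cl | starting material
6 | but-3-en-1-ylmagnesium bromide | C=CCC[Mg]Br | starting material
7 | 2-(trimethylsilyl)ethyl chlorooxoacetate | C[Si](C)(C)CCOC(=O)C(=O)Cl | intermediate
8 | 2-(trimethylsilyl)ethyl 2-oxohex-5-enoate | C=CCCC(=O)C(=O)OCC[Si](C)(C)C | intermediate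
9 | 2-(trimethylsilyl)ethyl (2R)-2-{2-[2,5-bis(tert-butyldimethylsilyloxy)phenyl]-2-oxoethyl}-2-(trimethylsilyloxy)hex-5-enoate | C=CCC[C@@](O[Si](C)(C)C)(CC(=O)c1cc(O[Si](C)(C)C(C)(C)C)ccc1O[Si](C)(C)C(C)(C)C)C(=O)OCC[Si](C)(C)C | intermediate
10 | 2-(trimethylsilyl)ethyl (2R)-2-{2-[2,5-bis(tert-butyldimethylsilyloxy)phenyl]-2-oxoethyl}-2-hydroxyhex-5-enoate | C=CCC[C@@](O)(CC(=O)c1cc(O[Si](C)(C)C(C)(C)C)ccc1O[Si](C)(C)C(C)(C)C)C(=O)OCC[Si](C)(C)C | intermediate
11 | but-2-yn-1-ol | CC#CCO | starting material
12 | diisobutylaluminium but-2-yn-1-olate | CC#CCO[Al](CC(C)C)CC(C)C | intermediate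
13 | [(2E)-4-(diisobutylaluminiooxy)but-2-en-2-yl]zirconocene chloride | C/C(=C\CO[Al](CC(C)C)CC(C)C)[Zr](Cl)(C1C=CC=C1)C1C=CC=C1 | intermediate
14 | (2E)-3-iodobut-2-en-1-ol | C/C(I)=C\CO | intermediate
15 | (2E)-1-bromo-3-iodobut-2-ene | C/C(I)=C\CBr | intermediate
16 | 2-methylprop-2-en-1-ol | CC(=C)CO | starting material
17 | dilithiated 2-methylprop-2-en-1-ol (lithium 2-(lithiomethyl)prop-2-en-1-olate) | [Li]CC(=C)CO[Li] | intermediate
18 | (5E)-6-iodo-2-methylidenehept-5-en-1-ol | C/C(I)=C\CCC(=C)CO | intermediate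
19 | (5E)-6-iodo-2-methylidenehept-5-en-1-yl 2,2,2-trichloroacetimidate | C/C(I)=C\CCC(=C)COC(=N)C(Cl)(Cl)Cl | intermediate
20 | 2-(trimethylsilyl)ethyl (2R)-2-{2-[2,5-bis(tert-butyldimethylsilyloxy)phenyl]-2-oxoethyl}-2-{[(5E)-6-iodo-2-methylidenehept-5-en-1-yl]oxy}hex-5-enoate | C=CCC[C@@](OCC(=C)CC/C=C(\C)I)(CC(=O)c1cc(O[Si](C)(C)C(C)(C)C)ccc1O[Si](C)(C)C(C)(C)C)C(=O)OCC[Si](C)(C)C | intermediate
21 | 2-(trimethylsilyl)ethyl (2R)-2-{2-[2,5-bis(tert-butyldimethylsilyloxy)phenyl]-2-oxoethyl}-6-[(3E)-4-iodopent-3-en-1-yl]-2,3,4,7-tetrahydrooxepine-2-carboxylate | C/C(I)=C\CCC1=CCC[C@@](CC(=O)c2cc(O[Si](C)(C)C(C)(C)C)ccc2O[Si](C)(C)C(C)(C)C)(C(=O)OCC[Si](C)(C)C)OC1 | intermediate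
22 | (2E)-3-(4-hydroxyphenyl)prop-2-enoic acid (p-coumaric acid) | OC(=O)/C=C/c1ccc(O)cc1 | starting material
23 | tert-butyldimethylsilyl (2E)-3-[4-(tert-butyldimethylsilyloxy)phenyl]prop-2-enoate | CC(C)(C)[Si](C)(C)OC(=O)/C=C/c1ccc(O[Si](C)(C)C(C)(C)C)cc1 | intermediate
24 | (2E)-3-[4-(tert-butyldimethylsilyloxy)phenyl]prop-2-enoic acid | OC(=O)/C=C/c1ccc(O[Si](C)(C)C(C)(C)C)cc1 | intermediate
25 | glycolic acid | OCC(=O)O | starting material
26 | (2E)-3-[4-(tert-butyldimethylsilyloxy)phenyl]prop-2-enoyl chloride | ClC(=O)/C=C/c1ccc(O[Si](C)(C)C(C)(C)C)cc1 | intermediate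
27 | {[(2E)-3-[4-(tert-butyldimethylsilyloxy)phenyl]prop-2-enoyl]oxy}acetic acid | OC(=O)COC(=O)/C=C/c1ccc(O[Si](C)(C)C(C)(C)C)cc1 | intermediate
28 | N-hydroxyphthalimide | ON1C(=O)c2ccccc2C1=O | starting material
29 | 1,3-dioxoisoindolin-2-yl {[(2E)-3-[4-(tert-butyldimethylsilyloxy)phenyl]prop-2-enoyl]oxy}acetate | O=C(COC(=O)/C=C/c1ccc(O[Si](C)(C)C(C)(C)C)cc1)ON1C(=O)c2ccccc2C1=O | intermediate
30 | 2-(trimethylsilyl)ethyl (2R)-2-{2-[2,5-bis(tert-butyldimethylsilyloxy)phenyl]-2-oxoethyl}-6-[(3E)-5-{[(2E)-3-[4-(tert-butyldimethylsilyloxy)phenyl]prop-2-enoyl]oxy}-4-methylpent-3-en-1-yl]-2,3,4,7-tetrahydrooxepine-2-carboxylate | C/C(COC(=O)/C=C/c1ccc(O[Si](C)(C)C(C)(C)C)cc1)=C\CCC1=CCC[C@@](CC(=O)c2cc(O[Si](C)(C)C(C)(C)C)ccc2O[Si](C)(C)C(C)(C)C)(C(=O)OCC[Si](C)(C)C)OC1 | intermediate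
31 | (2R)-2-[2-(2,5-dihydroxyphenyl)-2-oxoethyl]-6-[(3E)-5-{[(2E)-3-(4-hydroxyphenyl)prop-2-enoyl]oxy}-4-methylpent-3-en-1-yl]-2,3,4,7-tetrahydrooxepine-2-carboxylic acid | C/C(COC(=O)/C=C/c1ccc(O)cc1)=C\CCC1=CCC[C@@](CC(=O)c2cc(O)ccc2O)(C(=O)O)OC1 | target

Total step count: 15
Longest linear sequence: 8 steps (steps 5, 6, 7, 8, 9, 10, 14, 15, from but-2-yn-1-ol 11)

Steps most likely to fail

1. Step 14. The redox-active ester may be reduced to the carboxylate, or the (acyloxy)methyl radical may dimerise, before nickel captures it. The radical may also add to a cinnamate double bond, and low-valent nickel may ionise the newly formed allylic ester. Fallback: setting out from 21, a Stille coupling with (tributylstannyl)methanol (Pd(PPh3)4, 1,4-dioxane, 90 °C) should replace iodine by CH2OH with retention of geometry. This forms the same C4′–C5′ bond and gives the allylic alcohol 2-(trimethylsilyl)ethyl (2R)-2-{2-[2,5-bis(tert-butyldimethylsilyloxy)phenyl]-2-oxoethyl}-6-[(3E)-5-hydroxy-4-methylpent-3-en-1-yl]-2,3,4,7-tetrahydrooxepine-2-carboxylate F1. Steglich esterification of this alcohol with acid 24 (DCC, DMAP, CH2Cl2, 0 °C) comes back to the route at 30.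

2. Step 9. Capture of the allyl cation by the hindered, electron-poor tertiary hydroxyl may be slow. Rearrangement of the imidate to the N-allyl trichloroacetamide, cyclisation of the cation onto the iodoalkene, or acid-induced silyl loss could then outrun etherification. Fallback: setting out from 18, an Appel reaction (CBr4, PPh3, CH2Cl2, 0 °C) should give the allylic bromide (5E)-2-(bromomethyl)-6-iodohepta-1,5-diene F2. Alcohol 10 is then alkylated with this bromide by halide abstraction in a buffered, acid-free medium (AgOTf, 2,6-di-tert-butyl-4-methylpyridine, CH2Cl2, 0 °C → rt), which comes back to the route at 20.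

3. Step 7. Residual n-BuLi or the dilithio reagent may attack the vinyl iodide by iodine–lithium exchange, and the allylic bromide may undergo reductive coupling or elimination instead of clean SN2 alkylation. Fallback: setting out from 15, the kinetic lithium enolate of commercial 1-(tert-butyldimethylsilyloxy)propan-2-one (LDA, THF, −78 °C, deprotonation at the methyl group) should be alkylated by the bromide to give the ketone (5E)-1-(tert-butyldimethylsilyloxy)-6-iodohept-5-en-2-one F3. Wittig methylenation (Ph3P=CH2, THF, 0 °C) should then give the silyl ether tert-butyl{[(5E)-6-iodo-2-methylidenehept-5-en-1-yl]oxy}dimethylsilane F4. Desilylation with TBAF in THF comes back to the route at 18.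

Further compounds
F1 | step 14 | 2-(trimethylsilyl)ethyl (2R)-2-{2-[2,5-bis(tert-butyldimethylsilyloxy)phenyl]-2-oxoethyl}-6-[(3E)-5-hydroxy-4-methylpent-3-en-1-yl]-2,3,4,7-tetrahydrooxepine-2-carboxylate | C/C(CO)=C\CCC1=CCC[C@@](CC(=O)c2cc(O[Si](C)(C)C(C)(C)C)ccc2O[Si](C)(C)C(C)(C)C)(C(=O)OCC[Si](C)(C)C)OC1
F2 | step 9 | (5E)-2-(bromomethyl)-6-iodohepta-1,5-diene | C/C(I)=C\CCC(=C)CBr
F3 | step 7 | (5E)-1-(tert-butyldimethylsilyloxy)-6-iodohept-5-en-2-one | C/C(I)=C\CCC(=O)CO[Si](C)(C)C(C)(C)C
F4 | step 7 | tert-butyl{[(5E)-6-iodo-2-methylidenehept-5-en-1-yl]oxy}dimethylsilane | C/C(I)=C\CCC(=C)CO[Si](C)(C)C(C)(C)C
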